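The ring atoms run from C1 (the CH carrying the dienyl chain through C15) via C2, C3=C4, C7=C8, C11=C12 and C13 to C14 (CHOMe). The route rests on cutting C1–C14 of this 14-membered carbocycle. The triad C14(O)–C1(H)–C15(=CH2) is the retron of a carbonyl allylation with allyl transposition. One ligand-controlled Nozaki–Hiyama–Kishi macrocyclisation closes the ring, sets C1 and C14 (anti) and creates the exocyclic methylene. It is stereoconvergent, since the equilibrating allylchromium erases the geometry of the allylic bromide. The precursor is an open-chain C25 pentaenal, (E)-β,γ-unsaturated at the aldehyde end, with two Z-trisubstituted alkenes and a 2-alkylallyl bromide terminus.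

Key step: step 10

The ligand of step 10 has to expose the Re face of the aldehyde carbon C14. Either enantiomer can be made from the corresponding valinol, and the one that gives this sense is chosen by a test on a simple aliphatic aldehyde.

Step 1
Reactants: 1 neryl acetate
Product: 2 (2Z,6E)-8-hydroxy-3,7-dimethylocta-2,6-dien-1-yl acetate (future C6–C13)
Conditions: SeO2 (cat.), t-BuOOH, salicylic acid (cat.), CH2Cl2, 0 °C to rt
Reagents that add atoms: tert-butyl hydroperoxide, CC(C)(C)OO
Why: The Riley-type SeO2 allylic oxidation (ene reaction, then [2,3]-shift) attacks the electron-richer distal trisubstituted alkene at its E-methyl group, which fixes C11=C12 as E and leaves the acetate-deactivated Z-alkene alone.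

Step 2
Reactants: 2 (2Z,6E)-8-hydroxy-3,7-dimethylocta-2,6-dien-1-yl acetate
Product: 3 (2Z,6E)-8-bromo-3,7-dimethylocta-2,6-dien-1-yl acetate
Conditions: CBr4, PPh3, CH2Cl2, 0 °C
Reagents that add atoms: carbon tetrabromide, BrC(Br)(Br)Br
Why: The Appel reaction replaces the primary allylic hydroxyl by SN2 under neutral conditions, so both alkene geometries and the acetate survive.

Step 3
Reactants: 3 (2Z,6E)-8-bromo-3,7-dimethylocta-2,6-dien-1-yl acetate; 4 1,3-dithiane
Product: 7 (2Z,6E)-8-(1,3-dithian-2-yl)-3,7-dimethylocta-2,6-dien-1-ol, via 2-lithio-1,3-dithiane 5 (not isolated), via dithianyl acetate 6 (not isolated)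
Conditions: 4, n-BuLi, THF, −30 °C; 3, −78 °C; then MeOH, K2CO3 (cat.), rt
Reagents that add atoms: none
Why: In this Corey–Seebach umpolung the soft lithiodithiane displaces the primary allylic bromide by SN2 at −78 °C faster than it attacks the acetate, which installs C14 as a masked aldehyde, and carbonate-catalysed methanolysis in the same flask frees the C6 alcohol.

Step 4
Reactants: 7 (2Z,6E)-8-(1,3-dithian-2-yl)-3,7-dimethylocta-2,6-dien-1-ol
Product: 8 2-[(2E,6Z)-8-bromo-2,6-dimethylocta-2,6-dien-1-yl]-1,3-dithiane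
Conditions: CBr4, PPh3, CH2Cl2, −20 to 0 °C, used crude
Reagents that add atoms: carbon tetrabromide, BrC(Br)(Br)Br
Why: The Appel reaction works under neutral, cold conditions, so the neryl-type Z-allylic system is not ionised and keeps its geometry, and the thioacetal is inert.

Step 5
Reactants: 8 2-[(2E,6Z)-8-bromo-2,6-dimethylocta-2,6-dien-1-yl]-1,3-dithiane; 9 prenol (3-methylbut-2-en-1-ol)
Product: 11 (2Z,6Z,10E)-12-(1,3-dithian-2-yl)-3,7,11-trimethyldodeca-2,6,10-trien-1-ol (C2–C14), via prenol dianion 10 (not isolated)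
Conditions: 9, n-BuLi (2 equiv), TMEDA, Et2O, 0 °C to rt; then 8, THF, −78 to 0 °C; aq. work-up
Reagents that add atoms: none
Why: Alkoxide-directed allylic lithiation of prenol takes the proton from the methyl group cis to CH2OLi, and SN2 alkylation of this dianion at its terminal carbon forms C5–C6 with C3=C4 locked Z (dianion alkylation).

Step 6
Reactants: 11 (2Z,6Z,10E)-12-(1,3-dithian-2-yl)-3,7,11-trimethyldodeca-2,6,10-trien-1-ol
Product: 12 2-[(2E,6Z,10Z)-12-bromo-2,6,10-trimethyldodeca-2,6,10-trien-1-yl]-1,3-dithiane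
Conditions: CBr4, PPh3, CH2Cl2, −20 to 0 °C, used crude
Reagents that add atoms: carbon tetrabromide, BrC(Br)(Br)Br
Why: The Appel reaction gives SN2 replacement of the primary allylic hydroxyl at C2 without allylic transposition or Z/E erosion.

Step 7
Reactants: 12 2-[(2E,6Z,10Z)-12-bromo-2,6,10-trimethyldodeca-2,6,10-trien-1-yl]-1,3-dithiane; 13 5-bromo-2-methylpent-2-ene; 14 propargyl alcohol
Product: 17 (2Z,5Z,9Z,13E)-15-(1,3-dithian-2-yl)-6,10,14-trimethyl-2-(4-methylpent-3-en-1-yl)pentadeca-2,5,9,13-tetraen-1-ol, via homoprenylmagnesium bromide 15 (not isolated), via alkenylmagnesium alkoxide 16 (not isolated)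
Conditions: 13, Mg, Et2O; 14, CuI (cat.), Et2O, −10 °C to rt; then 12, THF, −30 to 0 °C; aq. work-up
Reagents that add atoms: none
Why: Copper-catalysed anti-carbomagnesiation of propargyl alcohol puts the homoprenyl group on the internal carbon (C15) and magnesium on the terminal carbon (C1) cis to the alkoxide in a five-membered chelate, and copper-catalysed SN2 allylation of this alkenyl Grignard by 12 forms C1–C2 with retention in both partners.

Step 8
Reactants: 17 (2Z,5Z,9Z,13E)-15-(1,3-dithian-2-yl)-6,10,14-trimethyl-2-(4-methylpent-3-en-1-yl)pentadeca-2,5,9,13-tetraen-1-ol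
Product: 18 the corresponding allylic bromide, 2-[(2E,6Z,10Z,13Z)-14-(bromomethyl)-2,6,10,18-tetramethylnonadeca-2,6,10,13,17-pentaen-1-yl]-1,3-dithiane
Conditions: CBr4, PPh3, CH2Cl2, −20 °C, used at once
Reagents that add atoms: carbon tetrabromide, BrC(Br)(Br)Br
Why: The Appel reaction acts on the only hydroxyl group, and the geometry of this alkene is of no consequence for the next C–C bond formation.

Step 9
Reactants: 18 2-[(2E,6Z,10Z,13Z)-14-(bromomethyl)-2,6,10,18-tetramethylnonadeca-2,6,10,13,17-pentaen-1-yl]-1,3-dithiane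
Product: 19 (3E,7Z,11Z,14Z)-15-(bromomethyl)-3,7,11,19-tetramethylicosa-3,7,11,14,18-pentaenal
Conditions: PhI(OCOCF3)2, NaHCO3, MeCN/H2O 9:1, 0 °C, 10 min
Reagents that add atoms: water, O
Why: In this oxidative dethioacetalisation with iodine(III), sulfur is by far the most oxidisable site, hydrolysis is over within minutes, and the bicarbonate buffer keeps the β,γ-unsaturated aldehyde out of conjugation and the allylic bromide intact.

Step 10
Reactants: 19 (3E,7Z,11Z,14Z)-15-(bromomethyl)-3,7,11,19-tetramethylicosa-3,7,11,14,18-pentaenal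
Product: 21 (1S,3E,7Z,11Z,14R)-3,7,11-trimethyl-14-(6-methylhepta-1,5-dien-2-yl)cyclotetradeca-3,7,11-trien-1-ol (C1 R and C14 S in the overview numbering), via allylchromium(III) species 20 (not isolated)
Conditions: CrCl2 (4 equiv), 1,8-bis(4-isopropyl-4,5-dihydrooxazol-2-yl)carbazole-type tridentate ligand (the enantiomer that furnishes 21), i-Pr2NEt, 4 Å MS, THF, rt; 19 added by syringe pump (final ca. 1 mM); aq. EDTA work-up
Reagents that add atoms: none
Why: Two single-electron transfers from Cr(II) insert chromium into the allylic C–Br bond only, and the resulting allylchromium(III) 20 equilibrates quickly by σ–π–σ (1,3-metallotropic) shifts, so the Z-bromide (or any E/Z mixture) is funnelled into the less hindered E-allyl species with chromium on the primary carbon. This species adds through its γ-carbon C1 to the aldehyde carbon C14 in a six-membered Zimmerman–Traxler chair; the closest known reaction types are the Nozaki–Hiyama–Kishi allylation macrocyclisation that gives 14-membered isopropenyl carbinols and the ligand-controlled asymmetric chromium allylation of aliphatic aldehydes. The 14-membered carbocycle closes in 14-exo-trig mode at the carbonyl group with SE2' transposition of the allyl unit, so that C15=CH2 ends up exocyclic. The anti relation follows from the E-allylchromium with C2 and C13 both equatorial in the chair, and the absolute configuration follows from the chiral ligand on chromium, which exposes the Re face of C14 and gives 14S and, through the chair, 1R. The step needs three selectivities: chemoselectivity (the organochromium ignores the five alkenes and is too weakly basic to enolise the aldehyde), γ- over α-attack (secured by the closed transition state, since α-attack would give a 16-membered ring), and cyclisation over oligomerisation (secured by slow addition at high dilution).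

Step 11
Reactants: 21 (1S,3E,7Z,11Z,14R)-3,7,11-trimethyl-14-(6-methylhepta-1,5-dien-2-yl)cyclotetradeca-3,7,11-trien-1-ol
Product: 23 target methyl ether CNP0391665.1, via sodium alkoxide 22 (not isolated)
Conditions: NaH, MeI, THF, 0 °C to rt
Reagents that add atoms: iodomethane, CI
Why: The Williamson ether synthesis methylates the alkoxide oxygen without breaking the C14–O bond, so neither stereocentre nor any alkene is touched.

Compound list
1 | neryl acetate, (2Z)-3,7-dimethylocta-2,6-dien-1-yl acetate | CC(=O)OC/C=C(/C)CCC=C(C)C | starting material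
2 | (2Z,6E)-8-hydroxy-3,7-dimethylocta-2,6-dien-1-yl acetate | CC(=O)OC/C=C(/C)CC/C=C(\C)CO | intermediate
3 | (2Z,6E)-8-bromo-3,7-dimethylocta-2,6-dien-1-yl acetate | CC(=O)OC/C=C(/C)CC/C=C(\C)CBr | intermediate
4 | 1,3-dithiane | C1CSCSC1 | starting material
5 | 2-lithio-1,3-dithiane | [Li]C1SCCCS1 | intermediate
6 | (2Z,6E)-8-(1,3-dithian-2-yl)-3,7-dimethylocta-2,6-dien-1-yl acetate | CC(=O)OC/C=C(/C)CC/C=C(\C)CC1SCCCS1 | intermediate
7 | (2Z,6E)-8-(1,3-dithian-2-yl)-3,7-dimethylocta-2,6-dien-1-ol | OC/C=C(/C)CC/C=C(\C)CC1SCCCS1 | intermediate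
8 | 2-[(2E,6Z)-8-bromo-2,6-dimethylocta-2,6-dien-1-yl]-1,3-dithiane | BrC/C=C(/C)CC/C=C(\C)CC1SCCCS1 | intermediate
9 | prenol, 3-methylbut-2-en-1-ol | CC(C)=CCO | starting material
10 | dilithiated prenol, lithium (Z)-4-lithio-3-methylbut-2-en-1-olate | [Li]OC/C=C(/C)C[Li] | intermediate
11 | (2Z,6Z,10E)-12-(1,3-dithian-2-yl)-3,7,11-trimethyldodeca-2,6,10-trien-1-ol | OC/C=C(/C)CC/C=C(/C)CC/C=C(\C)CC1SCCCS1 | intermediate
12 | 2-[(2E,6Z,10Z)-12-bromo-2,6,10-trimethyldodeca-2,6,10-trien-1-yl]-1,3-dithiane | BrC/C=C(/C)CC/C=C(/C)CC/C=C(\C)CC1SCCCS1 | intermediate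
13 | 5-bromo-2-methylpent-2-ene (homoprenyl bromide) | CC(C)=CCCBr | starting material
14 | propargyl alcohol | C#CCO | starting material
15 | (4-methylpent-3-en-1-yl)magnesium bromide | CC(C)=CCC[Mg]Br | intermediate
16 | bromomagnesium (Z)-3-(bromomagnesio)-2-(4-methylpent-3-en-1-yl)prop-2-en-1-olate (Mg on C1 cis to CH2O) | Br[Mg]/C=C(/CCC=C(C)C)CO[Mg]Br | intermediate
17 | (2Z,5Z,9Z,13E)-15-(1,3-dithian-2-yl)-6,10,14-trimethyl-2-(4-methylpent-3-en-1-yl)pentadeca-2,5,9,13-tetraen-1-ol | OC/C(CCC=C(C)C)=C\C/C=C(/C)CC/C=C(/C)CC/C=C(\C)CC1SCCCS1 | intermediate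
18 | 2-[(2E,6Z,10Z,13Z)-14-(bromomethyl)-2,6,10,18-tetramethylnonadeca-2,6,10,13,17-pentaen-1-yl]-1,3-dithiane | BrC/C(CCC=C(C)C)=C\C/C=C(/C)CC/C=C(/C)CC/C=C(\C)CC1SCCCS1 | intermediate
19 | (3E,7Z,11Z,14Z)-15-(bromomethyl)-3,7,11,19-tetramethylicosa-3,7,11,14,18-pentaenal | BrC/C(CCC=C(C)C)=C\C/C=C(/C)CC/C=C(/C)CC/C=C(\C)CC=O | intermediate
20 | reactive (E)-allylchromium(III) dichloride of the pentaenal (chiral ligand on Cr not drawn) | Cl[Cr](Cl)C/C(CCC=C(C)C)=C/C/C=C(/C)CC/C=C(/C)CC/C=C(\C)CC=O | intermediate
21 | (1S,3E,7Z,11Z,14R)-3,7,11-trimethyl-14-(6-methylhepta-1,5-dien-2-yl)cyclotetradeca-3,7,11-trien-1-ol | C=C(CCC=C(C)C)[C@H]1C/C=C(/C)CC/C=C(/C)CC/C=C(\C)C[C@@H]1O | intermediate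
22 | sodium alkoxide of 21 | C=C(CCC=C(C)C)[C@H]1C/C=C(/C)CC/C=C(/C)CC/C=C(\C)C[C@@H]1[O-].[Na+] | intermediate
23 | CNP0391665.1, methyl ether of 21 | C=C(CCC=C(C)C)[C@H]1C/C=C(/C)CC/C=C(/C)CC/C=C(\C)C[C@@H]1OC | target

Total step count: 11. Longest linear sequence: 11 steps (from neryl acetate 1).

Steps most likely to fail

Step 10. The conformational demands of the macrocyclic transition state may override the ligand, so that facial selection at C14 is weak, and intermolecular coupling may compete with ring closure.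
- The fallback separates ring closure from absolute control. It sets out from 19.
- Ligand-free CrCl2 in THF with the same slow addition should give the anti carbinol as a racemate, that is 21 together with its mirror-image carbinol F1.
- Esterification with (S)-2-methoxy-2-phenylacetic acid (DCC, DMAP) gives two diastereomers, the (S)-O-methylmandelate of 21 F2 and the (S)-O-methylmandelate of the mirror image F3. These are separated by chromatography.
- LiOH in THF/MeOH/H2O cleaves F2, and the route is rejoined at 21.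

Step 5. The delocalised dianion may be alkylated at its internal carbon, may attack the bromide in SN2' fashion, or may deprotonate the dithiane.
- The fallback makes the C4–C5 bond instead by a B-alkyl Suzuki–Miyaura coupling. It sets out from 7.
- MnO2 gives the (Z)-enal F4, and Wittig methylenation (Ph3P=CH2) gives the (Z)-triene F5.
- 9-BBN-H hydroborates only the monosubstituted terminal alkene and gives the B-alkyl-9-BBN F6.
- F6 is coupled with (Z)-3-iodobut-2-en-1-ol F7 (from but-2-yn-1-ol, Red-Al then I2) under PdCl2(dppf), AsPh3, Cs2CO3, DMF/H2O. The iodide geometry is retained, and the route is rejoined at 11.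

Step 9. The aldehyde may slip into conjugation and the allylic bromide may solvolyse in the aqueous oxidising medium.
- The fallback inverts the order, so that the halide never meets water. It sets out from 17.
- MeI, CaCO3 in aqueous MeCN unmasks the hydroxy aldehyde F8.
- The neutral NBS/Me2S reagent (Corey–Kim-type halogenation) then converts only the allylic alcohol into the bromide, and the route is rejoined at 19.

Further compounds
F1 | step 10 | (1R,3E,7Z,11Z,14S)-3,7,11-trimethyl-14-(6-methylhepta-1,5-dien-2-yl)cyclotetradeca-3,7,11-trien-1-ol (mirror image of 21) | C=C(CCC=C(C)C)[C@@H]1C/C=C(/C)CC/C=C(/C)CC/C=C(\C)C[C@H]1O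
F2 | step 10 | (S)-2-methoxy-2-phenylacetate of 21 | C=C(CCC=C(C)C)[C@H]1C/C=C(/C)CC/C=C(/C)CC/C=C(\C)C[C@@H]1OC(=O)[C@@H](OC)c1ccccc1
F3 | step 10 | (S)-2-methoxy-2-phenylacetate of F1 | C=C(CCC=C(C)C)[C@@H]1C/C=C(/C)CC/C=C(/C)CC/C=C(\C)C[C@H]1OC(=O)[C@@H](OC)c1ccccc1
F4 | step 5 | (2Z,6E)-8-(1,3-dithian-2-yl)-3,7-dimethylocta-2,6-dienal | O=C/C=C(/C)CC/C=C(\C)CC1SCCCS1
F5 | step 5 | 2-[(2E,6Z)-2,6-dimethylnona-2,6,8-trien-1-yl]-1,3-dithiane | C=C/C=C(/C)CC/C=C(\C)CC1SCCCS1
F6 | step 5 | 9-[(3Z,7E)-9-(1,3-dithian-2-yl)-4,8-dimethylnona-3,7-dien-1-yl]-9-borabicyclo[3.3.1]nonane | C(C/C=C(/C)CC/C=C(\C)CC1SCCCS1)B1C2CCCC1CCC2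
F7 | step 5 | (Z)-3-iodobut-2-en-1-ol | OC/C=C(/C)I
F8 | step 9 | (3E,7Z,11Z,14Z)-15-(hydroxymethyl)-3,7,11,19-tetramethylicosa-3,7,11,14,18-pentaenal | OC/C(CCC=C(C)C)=C\C/C=C(/C)CC/C=C(/C)CC/C=C(\C)CC=O
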